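**Analysis of the target**

Grevirobstol B (18) is an achiral 22-membered macrocycle in which two benzene rings are joined twice: an ether oxygen links C3(A) to C2(B), and an unbranched chain of sixteen methylene groups runs from C1(A) to C1(B). Ring A is 1,3,5-trisubstituted (chain, ether oxygen, free hydroxyl at C5(A)). Ring B is 1,2,3,5-tetrasubstituted: chain at C1(B), aryloxy at C2(B), hydroxyl groups at C3(B) and C5(B), with C4(B) and C6(B) bearing hydrogen. There is no stereocentre, so every selectivity question is one of chemo- and regiocontrol. The three phenols sit on two electron-rich rings that are prone to air oxidation and electrophilic substitution, so they are best kept masked until the last step. Two things make the synthesis hard: the entropic cost of the large ring, and the ether oxygen at C2(B), which is flanked by C1(B) and the oxygenated C3(B) on an electron-rich arene and is therefore a poor site for aromatic substitution or metal-mediated C–O coupling. The plan rests on reading ring B as a 5-alkylresorcinol: C1(B) to C4(B), with the aryloxy group on C2(B) and the oxygen on C3(B), is an α-aryloxy methyl enone in disguise, and C5(B) with C6(B) is the two-carbon unit of a malonate. Ring B can therefore be grown last, on a macrocycle that already holds ring A, the chain and the ether bond.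

**Retrosynthetic reasoning**

18 from 17. The last bonds cut are the two O–CH3 bonds. The ring A methyl ether is present from the first aromatic building block 4, and the ring B methyl ether arises on its own during aromatisation, so one Lewis-acid ether cleavage at the end frees all three phenols and nothing electron-rich has to be carried unprotected.

17 from 15 and 14. The C6(B)–CO2CH3 bond is removed by saponification and decarboxylation through acid 16, and ring B is taken back to the cyclohexane-1,3-dione oxidation level in 14. The oxygens at C3(B) and C5(B) are then simply the two carbonyl oxygens, so no oxygen has to be introduced onto an arene. The ester is kept through the aromatisation on purpose: it makes C6(B), next to the C1(B)–H bond, the activated site for halogenation, and its chelated enol at C5(B) leaves only the C3(B) carbonyl free to become an enol ether, so that a single methylation pattern (15) is expected.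

14 from 11 and 12. Ring B is opened at C1(B)–C6(B) and C4(B)–C5(B). This is where the strategy sits: the four carbons C1(B) to C4(B) are the enone of 11 and the other two come from dimethyl malonate 12. Cutting here, and not at an aryl–oxygen or aryl–carbon bond, means the congested substitution pattern around C2(B) is assembled from an sp2 carbon of an enone and never by substitution on a crowded arene. The forward reaction has to deliver conjugate addition and one defined Claisen closure.

11 from 10. The macrocycle is opened at C1(B)=C2(B), the enone double bond. An intramolecular Horner–Wadsworth–Emmons reaction between the ketophosphonate and the aldehyde of 10 closes the ring and creates the enone in the same event. The ring is large, flexible and unstrained, and the two reacting ends are unhindered.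

10 from 9, 8, 6 and 7. The aldehyde comes from the primary alcohol of 9. The O–C2(B) bond is traced to a rhodium carbenoid O–H insertion of diazo compound 7 into phenol 6, so the ether oxygen is attached while its phenol is still unhindered and ring B does not yet exist. A free primary alcohol would compete with the phenol for the carbenoid, so the chain terminus is carried as a benzyl ether. Placing the hydrogenation after the insertion lets one operation saturate the styrene and free the alcohol (8 to 9).

6 from 3 and 4, and 3 from 2 and 1. The chain is joined to ring A at its first C–C bond by a Wittig reaction between aldehyde 4 and ylide 5, which is generated from phosphonium salt 3. The aldehyde carbon of 4 plus the sixteen carbons of 1 give the seventeen carbons needed (sixteen methylenes and the future C1(B)). Salt 3 comes from bromide 2, the benzyl ether of 1.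

**Alternatives that were turned down**

Alternative 1: The ring would be opened in the chain next to ring B (C15'–C16', counting from ring A) and at the diaryl ether. One formyl group on C1(B) serves twice: it first activates a leaving group on C2(B) for displacement by the ring A phenoxide, then accepts the ylide. In the key step the seco phosphonium salt A2 is added slowly to a strong amide base at high dilution, and the ylide closes the 22-membered ring onto the ring B aldehyde to give the (Z)-alkene A1; hydrogenation and three O-demethylations would follow.
- For: both arenes are used as purchased, the route is convergent and short, and every reaction type is documented. On step count and on precedent for its key step it is stronger than the chosen route.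
- Against: the substitution has to take place on a ring whose methoxy groups at C3(B) and C5(B) lie ortho and para to the carbon under attack, exactly where the negative charge of the addition intermediate must reside. A single formyl group has to outweigh two donors, and the nucleophile must enter between two substituted carbons.
- Comparison: its risk lies in the very C–O bond that the chosen route forms by carbenoid insertion into an unhindered phenol. In exchange the chosen route accepts a longer sequence and an annulation on an untested type of enone.

Alternative 2: The C5(A)–O and C5(B)–O bonds would be made last, by C–H functionalisation of the bare macrocycle A3. Iridium-catalysed, sterically governed C–H borylation should go to the one C–H bond on each ring that has no ortho neighbour, and oxidation of both C–B bonds in the same flask would give diphenol A4, one demethylation short of 18.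
- For: it is the shortest conceivable endgame, needs no protecting group for the new hydroxyls, and its regiochemistry is predictable. On these points it is stronger.
- Against: A3 already contains the macrocycle and the hindered ether bond to C2(B), so the two real problems of the target are only moved into the synthesis of A3 and left unanswered. Both borylations must go to completion on one molecule, and the small methoxy group at C3(B) does not fully shield C4(B)–H, so partly borylated and regioisomeric products of similar polarity are likely.
- Comparison: the chosen route is longer but places every oxygen by construction (ring A from 4, ring B from two carbonyl groups) and addresses ring closure and ether formation with defined reactions.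

Alternative 3: Ring B would be traced through C5(B)–C6(B) back to a four-membered ring, the squaric-acid-derived alkenyl hydroxycyclobutenone A5, whose alkenyl group carries the chain and ring A. On heating, the cyclobutenone opens to a dienylketene, a 6π electrocyclisation forms C5(B)–C6(B), and tautomerisation gives hydroquinone A6 with oxygens on C2(B), C3(B) and C5(B).
- For: the thermal ring expansion is well established and regiodefined, and delivers all three ring B oxygens at once, with C3(B) already differentiated. In precedent for its key step it is stronger than the chosen annulation.
- Against: A6 has neither the macrocycle nor the ether bond. The two hydroquinone hydroxyls must still be told apart, the ring A silyl ether turned into a leaving group, and the 22-membered ring closed by a metal-mediated C–O coupling at the C2(B) hydroxyl, which is flanked by the isopropoxy group and the chain. The hardest bond would be formed last, as the macrocyclisation, and three different protecting groups must then be removed.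
- Comparison: the chosen route makes the ether bond first, closes the ring by olefination between unhindered partners, and needs no differentiation of ring B hydroxyls.

Key step: step 8

Remark on the chemistry: step 7 is expected to give mainly the (Z)-enone 11 (acetyl group trans to the chain); the (E)-isomer would serve equally, because step 8 consumes the double bond.

**Route**

Step 1
Reactants: 1 16-bromohexadecan-1-ol
Product: 2 benzyl 16-bromohexadecyl ether
Conditions: BnOC(=NH)CCl3, TfOH (cat.), CH2Cl2/cyclohexane, 0 °C → rt
Reagents that add atoms: benzyl 2,2,2-trichloroacetimidate, N=C(OCc1ccccc1)C(Cl)(Cl)Cl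
Why: Acid-catalysed O-benzylation with a trichloroacetimidate forms no alkoxide, so the primary bromide is not displaced; the benzyl ether keeps the chain terminus away from the carbenoid in step 4.

Step 2
Reactants: 2 benzyl 16-bromohexadecyl ether
Product: 3 [16-(benzyloxy)hexadecyl]triphenylphosphonium bromide
Conditions: PPh3, MeCN, reflux
Reagents that add atoms: triphenylphosphine, c1ccc(cc1)P(c1ccccc1)c1ccccc1
Why: SN2 quaternisation of the phosphine by an unhindered primary bromide; the benzyl ether is inert.

Step 3
Reactants: 3 [16-(benzyloxy)hexadecyl]triphenylphosphonium bromide; 4 3-hydroxy-5-methoxybenzaldehyde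
Product: 6 3-[(1Z)-17-(benzyloxy)heptadec-1-en-1-yl]-5-methoxyphenol, via ylide 5 (not isolated)
Conditions: 3, NaN(SiMe3)2 (1.2 equiv), THF, 0 °C; then 4 as its sodium salt (NaN(SiMe3)2, 1.0 equiv), −78 °C → rt
Reagents that add atoms: none
Why: Wittig olefination with a non-stabilised ylide; the phenol is carried as its phenoxide, which is meta to the formyl group and cannot deactivate it by resonance. The (Z)-alkene should predominate, but the geometry is irrelevant because the double bond is hydrogenated in step 5.

Step 4
Reactants: 6 3-[(1Z)-17-(benzyloxy)heptadec-1-en-1-yl]-5-methoxyphenol; 7 dimethyl (1-diazo-2-oxopropyl)phosphonate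
Product: 8 dimethyl (1-{3-[(1Z)-17-(benzyloxy)heptadec-1-en-1-yl]-5-methoxyphenoxy}-2-oxopropyl)phosphonate (racemic)
Conditions: Rh2(OAc)4 (2 mol %), ClCH2CH2Cl, 80 °C, slow addition of 7
Reagents that add atoms: none
Why: Rhodium carbenoid O–H insertion into a phenol forms the future O–C2(B) bond on an unhindered oxygen; the acceptor/acceptor carbenoid should prefer the O–H bond to cyclopropanation of the 1,2-disubstituted styrene. The new C–H stereocentre is formed racemic and is lost in step 7.

Step 5
Reactants: 8 dimethyl (1-{3-[(1Z)-17-(benzyloxy)heptadec-1-en-1-yl]-5-methoxyphenoxy}-2-oxopropyl)phosphonate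
Product: 9 dimethyl {1-[3-(17-hydroxyheptadecyl)-5-methoxyphenoxy]-2-oxopropyl}phosphonate (racemic)
Conditions: H2 (1 atm), 10% Pd/C, EtOAc/EtOH, rt
Reagents that add atoms: none
Why: Heterogeneous hydrogenation saturates the styrene and hydrogenolyses the benzyl ether in one operation; the ketone, the phosphonate and the aryl ethers are not reduced under these conditions.

Step 6
Reactants: 9 dimethyl {1-[3-(17-hydroxyheptadecyl)-5-methoxyphenoxy]-2-oxopropyl}phosphonate
Product: 10 dimethyl {1-[3-methoxy-5-(17-oxoheptadecyl)phenoxy]-2-oxopropyl}phosphonate (racemic)
Conditions: Dess–Martin periodinane, CH2Cl2, 0 °C → rt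
Reagents that add atoms: none
Why: Dess–Martin oxidation takes the primary alcohol to the aldehyde under near-neutral conditions that leave the acidic C–H of the ketophosphonate and the electron-rich aryl ether untouched.

Step 7
Reactants: 10 dimethyl {1-[3-methoxy-5-(17-oxoheptadecyl)phenoxy]-2-oxopropyl}phosphonate
Product: 11 22-membered macrocyclic (Z)-α-aryloxy methyl enone (ring A bridged from its ether oxygen through C(COCH3)=CH and sixteen CH2 groups back to C1(A))
Conditions: K2CO3, 18-crown-6, toluene, 65 °C, syringe-pump addition of 10 (final 1 mM)
Reagents that add atoms: none
Why: Intramolecular Horner–Wadsworth–Emmons olefination forms C1(B)=C2(B) and closes the unstrained, flexible 22-membered ring; slow addition keeps the stationary concentration low so that ring closure beats chain growth. The acetyl group should end up trans to the chain, which is the (Z)-isomer by priority rules.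

Step 8
Reactants: 11 macrocyclic (Z)-α-aryloxy methyl enone; 12 dimethyl malonate
Product: 14 macrocyclic methyl ester with ring B at the cyclohexane-1,3-dione level (CO2CH3 on C6(B); enol at C5(B); ketone at C3(B); aryloxy on C2(B) trans to the chain on C1(B); racemic), via Michael adduct 13 (not isolated)
Conditions: NaOMe (3 equiv), MeOH/THF, 65 °C; then 1 M HCl, 0 °C
Reagents that add atoms: none
Why: Methoxide forms the sodium enolate of 12, which adds to the β-carbon of 11 (the future C1(B)) to give 13 as its enolate; proton transfer moves the enolate to the acetyl methyl group (future C4(B)), which attacks one malonate ester carbonyl (future C5(B)) and expels methoxide, so that C1(B)–C6(B) and C4(B)–C5(B) are formed in one flask. The closest known reaction type is the Michael–Claisen condensation of malonates with alkylidene acetones, which gives 5-substituted cyclohexane-1,3-dione carboxylates. The six-membered carbocycle closes by a 6-(enolendo)-exo-trig acyl substitution. Deprotonation of the product to its β-dicarbonyl enolate is the sink that pulls the reversible Michael and Claisen equilibria forward, and the matching methoxide and methyl esters rule out ester scrambling. The two new stereocentres C1(B) and C2(B) are set under thermodynamic control, since C2(B) is α to the C3(B) ketone and epimerises under NaOMe, so the chain and the aryloxy group should end up trans-diequatorial; the compound is racemic and both centres vanish in step 9. The step needs conjugate and not carbonyl addition, which the soft, reversibly adding malonate anion provides, and a single Claisen mode, which is secured because only the acetyl methyl can reach an ester through a six-membered transition state (the enolate on the C2(B) side would have to close a four-membered ring). The aryloxy oxygen on the α-carbon lowers the electrophilicity of the β-carbon somewhat, but as an aryl ether it is a weak donor, and it cannot be eliminated because no carbanion is ever formed β to it.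

Step 9
Reactants: 14 macrocyclic ring B dione ester
Product: 15 methyl ester of Grevirobstol B 5(A),3(B)-di-O-methyl ether 6(B)-carboxylic acid
Conditions: I2 (1.5 equiv), MeOH, reflux
Reagents that add atoms: methanol, CO
Why: Iodine–methanol oxidative aromatisation of a cyclohexane-1,3-dione carboxylate: the C3(B) carbonyl should be converted into its methyl enol ether under the acid formed, iodination at the doubly activated C6(B) and loss of HI towards C1(B)–H introduce the missing unsaturation, and enolisation gives the arene. The chelated enol at C5(B) should stay a free phenol, and iodine without an added oxidant does not substitute the aryl ethers irreversibly.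

Step 10
Reactants: 15 methyl ester of Grevirobstol B 5(A),3(B)-di-O-methyl ether 6(B)-carboxylic acid
Product: 17 Grevirobstol B 5(A),3(B)-di-O-methyl ether, via carboxylic acid 16 (not isolated)
Conditions: NaOH (4 M aq), MeOH/1,4-dioxane, reflux, N2; then HCl to pH 1, 90 °C
Reagents that add atoms: none
Why: Saponification of the salicylate-type ester followed by protodecarboxylation; the ortho hydroxyl and para methoxy groups make ipso protonation of the acid easy, as in the known loss of CO2 from 2,4-dioxygenated 6-alkylbenzoic acids.

Step 11
Reactants: 17 Grevirobstol B 5(A),3(B)-di-O-methyl ether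
Product: 18 Grevirobstol B
Conditions: BBr3 (6 equiv), CH2Cl2, −78 °C → rt; then H2O
Reagents that add atoms: none
Why: Lewis-acid cleavage of both aryl methyl ethers by bromide attack at the methyl carbons; the diaryl ether survives because neither of its carbons can undergo that substitution.

**Compound list**

1 | 16-bromohexadecan-1-ol | OCCCCCCCCCCCCCCCCBr | starting material
2 | benzyl 16-bromohexadecyl ether | BrCCCCCCCCCCCCCCCCOCc1ccccc1 | intermediate
3 | [16-(benzyloxy)hexadecyl]triphenylphosphonium bromide | [Br-].c1ccccc1COCCCCCCCCCCCCCCCC[P+](c1ccccc1)(c1ccccc1)c1ccccc1 | intermediate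
4 | 3-hydroxy-5-methoxybenzaldehyde | COc1cc(O)cc(C=O)c1 | starting material
5 | [16-(benzyloxy)hexadecylidene]triphenylphosphorane (ylide) | c1ccccc1COCCCCCCCCCCCCCCCC=P(c1ccccc1)(c1ccccc1)c1ccccc1 | intermediate (not isolated)
6 | 3-[(1Z)-17-(benzyloxy)heptadec-1-en-1-yl]-5-methoxyphenol (Z expected as major isomer) | COc1cc(O)cc(c1)/C=C\CCCCCCCCCCCCCCCOCc1ccccc1 | intermediate
7 | dimethyl (1-diazo-2-oxopropyl)phosphonate | COP(=O)(OC)C(=[N+]=[N-])C(C)=O | starting material
8 | dimethyl (1-{3-[(1Z)-17-(benzyloxy)heptadec-1-en-1-yl]-5-methoxyphenoxy}-2-oxopropyl)phosphonate, racemic | COc1cc(OC(C(C)=O)P(=O)(OC)OC)cc(c1)/C=C\CCCCCCCCCCCCCCCOCc1ccccc1 | intermediate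
9 | dimethyl {1-[3-(17-hydroxyheptadecyl)-5-methoxyphenoxy]-2-oxopropyl}phosphonate, racemic | COc1cc(OC(C(C)=O)P(=O)(OC)OC)cc(c1)CCCCCCCCCCCCCCCCCO | intermediate
10 | dimethyl {1-[3-methoxy-5-(17-oxoheptadecyl)phenoxy]-2-oxopropyl}phosphonate, racemic | COc1cc(OC(C(C)=O)P(=O)(OC)OC)cc(c1)CCCCCCCCCCCCCCCCC=O | intermediate
11 | 22-membered macrocyclic (Z)-α-aryloxy methyl enone of ring A | COc1cc2cc(c1)O/C(C(C)=O)=C\CCCCCCCCCCCCCCCC2 | intermediate
12 | dimethyl malonate | COC(=O)CC(=O)OC | starting material
13 | macrocyclic Michael adduct, dimethyl malonate unit on the former β-carbon, mixture of racemic diastereomers | COc1cc2cc(c1)OC(C(C)=O)C(C(C(=O)OC)C(=O)OC)CCCCCCCCCCCCCCCC2 | intermediate (not isolated)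
14 | macrocyclic methyl ester with ring B as trans-2-aryloxy-1-alkyl cyclohexane-3,5-dione 6-carboxylate (ring B locants), enol form, racemic, one enantiomer drawn | COc1cc2cc(c1)O[C@@H]1C(=O)CC(O)=C(C(=O)OC)[C@H]1CCCCCCCCCCCCCCCC2 | intermediate
15 | methyl ester of Grevirobstol B 5(A),3(B)-di-O-methyl ether 6(B)-carboxylic acid | COc1cc2cc(c1)Oc1c(OC)cc(O)c(C(=O)OC)c1CCCCCCCCCCCCCCCC2 | intermediate
16 | Grevirobstol B 5(A),3(B)-di-O-methyl ether 6(B)-carboxylic acid | COc1cc2cc(c1)Oc1c(OC)cc(O)c(C(=O)O)c1CCCCCCCCCCCCCCCC2 | intermediate (not isolated)
17 | Grevirobstol B 5(A),3(B)-di-O-methyl ether | COc1cc2cc(c1)Oc1c(OC)cc(O)cc1CCCCCCCCCCCCCCCC2 | intermediate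
18 | Grevirobstol B | Oc1cc2cc(c1)Oc1c(O)cc(O)cc1CCCCCCCCCCCCCCCC2 | target

**Step count and risk**

Total step count: 11. Longest linear sequence: 11 steps (1 to 18); 4, 7 and 12 enter as purchased compounds.

Least certain steps:

Step 8 (key step). The conjugate addition may be slow and reversible. The aryloxy oxygen feeds electron density towards the β-carbon and the acceptor is substituted at the α-carbon, so retro-Michael reaction and base-induced deconjugation of the enone could outrun the Claisen closure.
Fallback, from 11, rejoining at 17: the two carbons would be added under Lewis acid activation. Mukaiyama–Michael addition of 1-methoxy-1-(trimethylsilyloxy)ethene to 11 with TiCl4 in CH2Cl2 at −78 °C, where the Lewis acid can chelate the ketone and ether oxygens and the addition is not reversible, would give after aqueous work-up the macrocyclic δ-keto ester, methyl acetate unit on the former β-carbon, F1. KOtBu in THF would then close ring B by Claisen condensation of the acetyl methyl onto the ester to give the macrocyclic 4-aryloxy-5-alkylcyclohexane-1,3-dione F2. I2 in refluxing MeOH would aromatise F2 to a resorcinol monomethyl ether, namely 17 and possibly its regioisomer Grevirobstol B 5(A),5(B)-di-O-methyl ether F3. The two need not be separated, since step 11 converts both into 18.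

Step 7. Ring closure by the trisubstituted, doubly stabilised phosphonate carbanion may be slow at the dilution needed, so that olefination between molecules and aldol self-condensation of the aldehyde take over.
Fallback, from 6, rejoining at 11: the ring would be closed with the more nucleophilic ester-stabilised phosphonate and the ketone made afterwards.
- Rh2(OAc)4-catalysed O–H insertion of methyl diazo(dimethoxyphosphoryl)acetate into 6 would give methyl 2-{3-[(1Z)-17-(benzyloxy)heptadec-1-en-1-yl]-5-methoxyphenoxy}-2-(dimethoxyphosphoryl)acetate F4.
- Hydrogenation as in step 5 would give methyl 2-(dimethoxyphosphoryl)-2-[3-(17-hydroxyheptadecyl)-5-methoxyphenoxy]acetate F5.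
- Dess–Martin oxidation would give methyl 2-(dimethoxyphosphoryl)-2-[3-methoxy-5-(17-oxoheptadecyl)phenoxy]acetate F6.
- Ring closure with LiCl and DBU in MeCN/THF at high dilution would give the macrocyclic methyl (Z)-2-aryloxy enoate F7.
- MeNH(OMe)·HCl with iPrMgCl would convert F7 into the macrocyclic N-methoxy-N-methylamide F8, and MeMgBr would turn F8 into 11.

This answers the reactivity problem; chain growth is still controlled by dilution.

Step 4. The carbenoid may be diverted: cyclopropanation of the styrene, attack on the electron-rich ring A or on the benzyl ether oxygen, or dimerisation of the carbene would all consume 7 without forming the ether bond.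
Fallback, from 6, rejoining at 8: the O–C bond would be made by substitution and the ketone added afterwards. Alkylation of 6 with (dimethoxyphosphoryl)methyl trifluoromethanesulfonate and Cs2CO3 in MeCN would give dimethyl ({3-[(1Z)-17-(benzyloxy)heptadec-1-en-1-yl]-5-methoxyphenoxy}methyl)phosphonate F9. Deprotonation with LiN(iPr)2 (2.2 equiv) in THF at −78 °C and acylation of the phosphonate carbanion with N-methoxy-N-methylacetamide would give 8.

Step 9. Iodination may go astray: at C4(B) between the two carbonyl groups, or on the electron-rich rings once ring B is aromatic. Enol ether formation may also be incomplete, giving a mixture of ring B methylation states. These converge in step 11 but would lower the amount of pure 15.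
Fallback, from 14, rejoining at 18: dehydrogenation by hydride abstraction, which brings no electrophilic halogen near the two rings and forms no methyl ether. DDQ in 1,4-dioxane at 80 °C would give the methyl ester of Grevirobstol B 5(A)-O-methyl ether 6(B)-carboxylic acid F10. The conditions of step 10 would take F10 through Grevirobstol B 5(A)-O-methyl ether 6(B)-carboxylic acid F11 (not isolated) to Grevirobstol B 5(A)-O-methyl ether F12, and the conditions of step 11 would convert F12 into 18.

**Further compounds**

F1 | step 8 | macrocyclic δ-keto ester, methyl acetate unit on the former β-carbon of 11, mixture of racemic diastereomers | COc1cc2cc(c1)OC(C(C)=O)C(CC(=O)OC)CCCCCCCCCCCCCCCC2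
F2 | step 8 | macrocyclic 4-aryloxy-5-alkylcyclohexane-1,3-dione (ring B without the ester), racemic | COc1cc2cc(c1)OC1C(=O)CC(=O)CC1CCCCCCCCCCCCCCCC2
F3 | step 8 | Grevirobstol B 5(A),5(B)-di-O-methyl ether | COc1cc2cc(c1)Oc1c(O)cc(OC)cc1CCCCCCCCCCCCCCCC2
F4 | step 7 | methyl 2-{3-[(1Z)-17-(benzyloxy)heptadec-1-en-1-yl]-5-methoxyphenoxy}-2-(dimethoxyphosphoryl)acetate, racemic | COc1cc(OC(C(=O)OC)P(=O)(OC)OC)cc(c1)/C=C\CCCCCCCCCCCCCCCOCc1ccccc1
F5 | step 7 | methyl 2-(dimethoxyphosphoryl)-2-[3-(17-hydroxyheptadecyl)-5-methoxyphenoxy]acetate, racemic | COc1cc(OC(C(=O)OC)P(=O)(OC)OC)cc(c1)CCCCCCCCCCCCCCCCCO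
F6 | step 7 | methyl 2-(dimethoxyphosphoryl)-2-[3-methoxy-5-(17-oxoheptadecyl)phenoxy]acetate, racemic | COc1cc(OC(C(=O)OC)P(=O)(OC)OC)cc(c1)CCCCCCCCCCCCCCCCC=O
F7 | step 7 | macrocyclic methyl (Z)-2-aryloxy enoate, methyl ester counterpart of 11 | COc1cc2cc(c1)O/C(C(=O)OC)=C\CCCCCCCCCCCCCCCC2
F8 | step 7 | macrocyclic (Z)-2-aryloxy N-methoxy-N-methyl enamide | COc1cc2cc(c1)O/C(C(=O)N(C)OC)=C\CCCCCCCCCCCCCCCC2
F9 | step 4 | dimethyl ({3-[(1Z)-17-(benzyloxy)heptadec-1-en-1-yl]-5-methoxyphenoxy}methyl)phosphonate | COc1cc(OCP(=O)(OC)OC)cc(c1)/C=C\CCCCCCCCCCCCCCCOCc1ccccc1
F10 | step 9 | methyl ester of Grevirobstol B 5(A)-O-methyl ether 6(B)-carboxylic acid | COc1cc2cc(c1)Oc1c(O)cc(O)c(C(=O)OC)c1CCCCCCCCCCCCCCCC2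
F11 | step 9 | Grevirobstol B 5(A)-O-methyl ether 6(B)-carboxylic acid | COc1cc2cc(c1)Oc1c(O)cc(O)c(C(=O)O)c1CCCCCCCCCCCCCCCC2
F12 | step 9 | Grevirobstol B 5(A)-O-methyl ether | COc1cc2cc(c1)Oc1c(O)cc(O)cc1CCCCCCCCCCCCCCCC2
A1 | alternative 1 | (Z)-15',16'-didehydro Grevirobstol B tri-O-methyl ether | COc1cc(OC)c2c(c1)/C=C\CCCCCCCCCCCCCCc1cc(OC)cc(c1)O2
A2 | alternative 1 | {15-[3-(2-formyl-4,6-dimethoxyphenoxy)-5-methoxyphenyl]pentadecyl}triphenylphosphonium bromide | COc1cc(OC)c(Oc2cc(OC)cc(CCCCCCCCCCCCCCC[P+](c3ccccc3)(c3ccccc3)c3ccccc3)c2)c(C=O)c1.[Br-]
A3 | alternative 2 | 5(A),5(B)-dideoxy Grevirobstol B 3(B)-O-methyl ether (bare macrocycle) | COc1cccc2c1Oc1cccc(c1)CCCCCCCCCCCCCCCC2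
A4 | alternative 2 | Grevirobstol B 3(B)-O-methyl ether | COc1cc(O)cc2c1Oc1cc(O)cc(c1)CCCCCCCCCCCCCCCC2
A5 | alternative 3 | 4-hydroxy-3-isopropoxy-4-{18-[3-methoxy-5-(triisopropylsilyloxy)phenyl]octadec-1-en-2-yl}cyclobut-2-en-1-one | C=C(CCCCCCCCCCCCCCCCc1cc(OC)cc(O[Si](C(C)C)(C(C)C)C(C)C)c1)C1(O)C(OC(C)C)=CC1=O
A6 | alternative 3 | 2-isopropoxy-6-{16-[3-methoxy-5-(triisopropylsilyloxy)phenyl]hexadecyl}benzene-1,4-diol | CC(C)Oc1cc(O)cc(CCCCCCCCCCCCCCCCc2cc(OC)cc(O[Si](C(C)C)(C(C)C)C(C)C)c2)c1O
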